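# Proposed total synthesis of CNP0330487.1 via a decalin-to-hydroazulene 1,2-shift

## Structural features

The target is a daucane sesquiterpenoid ester: a trans-fused bicyclo[5.3.0]decane in which a cyclopentane (C1–C5) and a cycloheptane (C1, C5–C10) share the C1–C5 bond. C1 is quaternary (angular methyl, defining the β face). C4 is a tertiary carbinol carrying isopropyl with its hydroxyl β, C5 carries its hydrogen α, and C6 carries the vanillate α. These four centres are contiguous, while the fifth, the allylic carbinol C9 (hydroxyl α, cis to O6), lies across the seven-membered ring beside the exocyclic C8=C14 methylene. Fragile elements are the tertiary alcohol (an aldol, open to retro-aldol cleavage and dehydration while C6 is a ketone), the aryl ester with its free phenol, and the 1,1-disubstituted alkene with its allylic alcohol. The real difficulty is the congested C1/C4/C5/C6 array with a trans ring fusion, plus two cis oxygens (C6, C9) on a flexible cycloheptane. The key step exploits the C4(OH)–C5(H)–C6(O) triad with C1 bonded to C5. A C6 ketone flanked by a C5 that holds both C1 and an oxygenated C4 is the residue of a pinacol-type 1,2-shift of the C1–C6 fusion bond of a decalin onto C5. That shift contracts ring A (C1–C6) to the cyclopentane and expands ring B (C1, C6–C10) to the cycloheptanone.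

## Logic of the disconnections

27 ⇒ 26. Cut: the O–Si bond on the phenol. A free phenol would interfere with acylation, the titanium methylene reagent and SeO2, so it is unveiled last. The forward step must spare the aryl ester, the allylic alcohol and the tertiary alcohol.

26 ⇒ 25. Cut: the C9–O bond. Allylic C–H oxidation beside the C8=C14 methylene avoids carrying a second secondary hydroxyl. Placing it after acylation of O6 means O6 and O9 never compete for the acid, and C7 is deactivated by the neighbouring ester. The forward step must choose C9 over C7 and the α face over the β face.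

25 ⇒ 24 ⇒ 23. Cut: C8=C14, then the two C8–O bonds of the dioxolane. The C8 ketone is what the annulation delivers, and it stays masked through all earlier steps. Since 24 is a β-acyloxy ketone, the methylenation must be non-basic.

23 ⇒ 19 + 22, and 22 ⇒ 20. Cut: the ester C(=O)–O6 bond. The union is convergent, and only the secondary hydroxyl of 19 can acylate. Acylation proceeds with retention, so C6 must already be correct in 19.

19 ⇒ 18. Cut: the C6–H bond. Hydride must arrive on the hindered β face, so the forward step has to deliver it internally from the β hydroxyl on C4.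

18 ⇒ 17 (key). Cut C1–C5 and reconnect C1–C6. The hydroazulene becomes a decalin that a Robinson annulation can build, and the triad becomes a 4,6-diol with a leaving group on C5. The forward shift is a backside displacement at C5, which makes three demands:
- the leaving group on C5 and the oxygen on C4 must both be β (they become 4β-OH and, after inversion, 5α-H);
- the C1–C6 bond must be anti-periplanar to the C5–leaving-group bond;
- the C6–C7 bond must not be.

A C4–C5 oxirane on the β face cannot meet the second demand, on a dihedral-angle analysis of the half-chair conformers. In the trans-fused 6α-ol the ring fusion locks ring A so that the axial C6–O bond is anti to C5–O and C1–C6 is gauche. In the cis-fused 6β-ol the bond nearest to anti is C6–C7, which would migrate instead. The precursor is therefore corrected to the cis-fused all-β triol 5-sulfonate 17. In its ring A chair with isopropyl equatorial, C5–OMs is equatorial and anti to C1–C6, and C7 is gauche. O4 is carried through as the future C4 hydroxyl, and there is no choice between C4–O and C5–O cleavage. The bond formed, the two rings made and both skeletons are unchanged, and 18 is the same ketone.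

17 ⇒ 16 ⇒ 14. Cut: the S–O bond, then the C4–O and C5–O bonds. A syn-dihydroxylation of the C4=C5 alkene steered by the 6β-hydroxyl places all three oxygens on one face. The forward step must overcome the usual anti preference of osmylation next to an allylic oxygen.

14 ⇒ 12 ⇒ 11 ⇒ 9. Cut: the C4=C5 alkene back to a C5–Se bond, then C5–Se and the C6–O bond back to the C5=C6 alkene. The tertiary 6β-carbinol with transposed unsaturation comes from a β-epoxide by selenide opening and selenoxide elimination. The demands are an epoxide syn to the angular methyl (bromohydrin route) and a hydrogen on C4 syn to selenium, which requires isopropyl cis to methyl in 9.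

9 ⇒ 8 ⇒ 7 ⇒ 2 + 4. Cut: the dioxolane, then C6=C7 and C1–C10 (Robinson annulation). This reduces the decalin to a cyclohexanone and a four-carbon enone. The forward Michael step must create quaternary C1 with methyl cis to isopropyl, against the substrate's own preference, which is the job of the recoverable auxiliary 3.

2 ⇒ 1. Cut: four C–H bonds. Saturating both alkenes of 1 gives the annulation donor in one step and keeps the stereocentre that later places H4.

## Other disconnections considered

Alternative 1: The cut is both ring C–O bonds (C6–O and C9–O) at once. The forward key step is sensitised photooxygenation of the 6,8-diene A2, which carries CH2SiMe3 on C8. Singlet oxygen adds across C6 and C9 on the face away from the C1 methyl to give endoperoxide A1. O–O reduction and protodesilylation of the allylsilane would then give the cis-6,9-diol with the C8=C14 methylene.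
- In its favour: one concerted cycloaddition fixes both oxygens and their cis relationship. On this point it is better than the chosen plan, which needs a directed reduction for C6 and a late allylic oxidation for C9. It also reaches the methylene without a ketone olefination.
- Against it here: A2 already contains the complete trans-fused core with C1, C4 and C5 set, so the hard part of the skeleton is left unsolved. Ene reaction at C10–H or C14–H can compete. The two secondary hydroxyls released must then be told apart for acylation at O6 only, a problem the chosen plan avoids.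
- Comparison: better on the oxygenation pattern and mechanistically more forgiving (a cycloaddition against a shift that needs exact alignment). It is silent on the C1/C4/C5 triad, and overall longer once A2 has to be made.

Alternative 2: The cut is C7–C8 and C1–C10, dividing the seven-membered ring into the vinylcyclopentene A4 and the vinyldiazoacetate A5. In the forward step Rh2(S-DOSP)4, or its enantiomer, forms a vinylcarbenoid that cyclopropanates the vinyl group. Cope rearrangement of the cis-divinylcyclopropane then closes the ring and creates quaternary C1, giving A3.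
- In its favour: the cycloheptadiene and C1 arise in one catalytic enantioselective step from achiral pieces. In convergence and in step economy for the bare skeleton it is better than the chosen plan. It is also better in using a catalyst where the chosen plan uses a stoichiometric auxiliary.
- Against it here: A3 lacks C4, C5, C6 and C9 as stereocentres. The isopropyl carbinol must be added to the unmasked ketone beside quaternary C1, the C5=C6 alkene must be turned into 5α-H/6α-O, and the C8 ester must be reworked into a methylene with oxygen at C9. The Cope step must also form a quaternary centre from a tetrasubstituted alkene terminus.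
- Comparison: the chosen shift sets C5 and fixes the ring fusion in the ring-forming step and carries C4 through untouched; the alternative postpones both. The total step count is probably similar.

Alternative 3: The cut is C3–C4. In the forward step Rh2(OAc)4 turns diazomethyl ketone A7 into a carbenoid at C3 that inserts into the C4–H bond of the silyloxy-substituted side chain on C5 with retention. This closes the cyclopentane as the C2 ketone A6.
- In its favour: five-membered-ring insertion into an oxygen-activated methine is favourable, and retention transfers the carbinol configuration to C4. In stereospecificity it is the equal of the chosen 1,2-shift, and the ester and ketal can already be in place.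
- Against it here: A7 needs C1, C5, C6 and the side-chain carbinol set beforehand on a cycloheptane, so the stereochemical problem is moved, not solved. Insertion at C6–H or C9–H can compete. The extra C2 ketone must afterwards be removed in the presence of an aryl ester.
- Comparison: it builds only the five-membered ring where the chosen step builds both rings from an annulation product, and its step economy is worse.

Key step: step 10

Remark: daucane numbering is used for every bicyclic compound, decalins included; β is the face of the C1 methyl group; 2 is used as its C2-epimer mixture because C2 is planarised in step 2.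

## Route

Step 1
Reactants: 1 (S)-carvone
Product: 2 (2S,5S)-2-methyl-5-(propan-2-yl)cyclohexan-1-one (carvomenthone)
Conditions: H2 (1 atm), Pd/C, EtOAc, rt
Reagents that add atoms: none
Why: Heterogeneous hydrogenation saturates the enone C=C and the isopropenyl group and leaves the ketone; the C5 stereocentre is kept and the new C2 centre need not be controlled.

Step 2
Reactants: 2 carvomenthone; 3 (S)-1-phenylethylamine; 4 methyl vinyl ketone
Product: 7 (2R,5S)-2-methyl-2-(3-oxobutyl)-5-(propan-2-yl)cyclohexan-1-one, via imine 5 (not isolated), via Michael adduct imine 6 (not isolated)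
Conditions: 3, TsOH (cat.), toluene, reflux, azeotropic removal of water; then 4, THF, 40 °C; then AcOH–H2O, rt
Reagents that add atoms: water, O
Why: Chiral-imine Michael addition: the imine reacts through its more substituted secondary enamine tautomer in an aza-ene-like transition state, and the (S)-phenylethyl group shields one face so that C1 becomes quaternary with methyl cis to isopropyl; aqueous acid then frees the ketone and the auxiliary.

Step 3
Reactants: 7 diketone
Product: 8 (4aR,7S)-4a-methyl-7-(propan-2-yl)-4,4a,5,6,7,8-hexahydronaphthalen-2(3H)-one
Conditions: NaOMe (cat.), MeOH, 60 °C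
Reagents that add atoms: none
Why: The Robinson annulation is completed by intramolecular aldol condensation of the methyl ketone onto the ring ketone and dehydration; no stereocentre is touched.

Step 4
Reactants: 8 enone
Product: 9 8,8-ethylenedioxy-4β-isopropyl-1β-methyldecal-5-ene
Conditions: HOCH2CH2OH, TsOH (cat.), benzene, reflux, azeotropic removal of water
Reagents that add atoms: ethylene glycol, OCCO
Why: Acid-catalysed ketalisation of the conjugated enone passes through the dienol and gives the β,γ-unsaturated dioxolane, which puts the alkene at C5=C6.

Step 5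
Reactants: 9 alkene ketal
Product: 11 5β,6β-epoxy-8,8-ethylenedioxy-4β-isopropyl-1β-methyldecalin, via bromohydrin 10 (not isolated)
Conditions: NBS, THF–H2O, 0 °C; then K2CO3, MeOH, rt
Reagents that add atoms: water, O
Why: Bromohydrin formation and closure: the bromonium ion forms on the α face away from the angular methyl, water opens it trans-diaxially from the β face, and base closes the alkoxide onto the bromide carbon with inversion; this gives the epoxide syn to the methyl and sets C6–O β.

Step 6
Reactants: 11 β-epoxide
Product: 12 8,8-ethylenedioxy-4β-isopropyl-1β-methyl-5α-(phenylselanyl)decalin-6β-ol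
Conditions: PhSeSePh, NaBH4, EtOH, reflux
Reagents that add atoms: diphenyl diselenide, c1ccc(cc1)[Se][Se]c1ccccc1
Why: SN2 opening of the epoxide by the selenolate at the secondary carbon C5 with inversion leaves the tertiary 6β-alcohol of a cis-fused decalin and puts selenium on the α face beside H4.

Step 7
Reactants: 12 hydroxy selenide
Product: 14 8,8-ethylenedioxy-4-isopropyl-1β-methyldecal-4-en-6β-ol, via selenoxide 13 (not isolated)
Conditions: 30% H2O2, pyridine, CH2Cl2, 0 °C to rt
Reagents that add atoms: none
Why: Oxidation to the selenoxide and syn-elimination; the only syn β-hydrogen is H4 because C6 carries none, so the alkene forms at C4=C5 and the carvone-derived centre C4 is erased after it has done its work.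

Step 8
Reactants: 14 allylic alcohol
Product: 16 8,8-ethylenedioxy-4α-isopropyl-1β-methyldecalin-4β,5β,6β-triol, via osmate ester 15 (not isolated)
Conditions: OsO4 (1 equiv), TMEDA, CH2Cl2, −78 °C; then aq. Na2SO3, THF, 40 °C
Reagents that add atoms: osmium tetroxide, O=[Os](=O)(=O)=O
Why: Hydrogen-bond-directed dihydroxylation: the OsO4·TMEDA complex accepts a hydrogen bond from the 6β-hydroxyl and adds to the alkene face syn to it, so both new C–O bonds (C4, C5) are β; sulfite then cleaves the osmate ester.

Step 9
Reactants: 16 triol
Product: 17 8,8-ethylenedioxy-4β,6β-dihydroxy-4α-isopropyl-1β-methyldecalin-5β-yl methanesulfonate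
Conditions: MsCl, pyridine, 0 °C
Reagents that add atoms: methanesulfonyl chloride, CS(=O)(=O)Cl
Why: Sulfonylation of the only secondary hydroxyl; the two tertiary hydroxyls do not react under these conditions.

Step 10
Reactants: 17 hydroxy mesylate
Product: 18 8,8-ethylenedioxy-4β-hydroxydaucan-6-one
Conditions: Et3Al, CH2Cl2, −78 to 0 °C; aq. potassium sodium tartrate
Reagents that add atoms: none
Why: Et3Al converts both tertiary hydroxyls into aluminium alkoxides and activates the sulfonate; the oxygen on C6 pushes as the C1–C6 σ-bond, which is anti-periplanar to the equatorial C5–OMs bond in the ring A chair that keeps isopropyl equatorial, shifts to C5 and expels mesylate, leaving the C6 ketone. This is the pinacol-type (semipinacol) rearrangement of a β-hydroxy sulfonate, the long-established passage from decalin-diol monosulfonates to hydroazulenones, here in its organoaluminium-promoted form. The cyclopentane closes by the 1,2-alkyl shift itself (new C1–C5 bond, ring A contracted), and the cycloheptanone arises by ring expansion because C6 stays bonded to C5 and C7 while C1 now reaches it through C5. C5 is the only new stereocentre and is inverted stereospecifically, so the 5β-sulfonate from step 8 fixes H5 α and the trans ring fusion; C1 and C4 are untouched. The step needs C1, not C7 or C3, to migrate: C7 is gauche to the leaving group in this chair and cannot move, and C3 (pushed by O4) is also anti but is a methylene competing with a fully substituted carbon of much higher migratory aptitude. Epoxide formation and elimination are closed off because both flanking oxygens are cis to the sulfonate and C4 and C6 bear no hydrogen. The aluminium aldolate that results should resist retro-aldol cleavage until the neutral work-up.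

Step 11
Reactants: 18 hydroxy ketone
Product: 19 8,8-ethylenedioxydaucane-4β,6α-diol
Conditions: Me4NBH(OAc)3, MeCN–AcOH, −30 to 0 °C
Reagents that add atoms: none
Why: Directed reduction of a β-hydroxy ketone (Evans–Saksena reduction): the acetoxyborohydride exchanges onto the C4 hydroxyl and passes hydride within the molecule to the β face of C6, giving the 6α-alcohol that an external hydride attacking the open α face would not give.

Step 12
Reactants: 20 vanillic acid
Product: 22 4-(tert-butyldimethylsilyloxy)-3-methoxybenzoic acid, via bis-silyl derivative 21 (not isolated)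
Conditions: TBSCl, imidazole, DMF, rt; then K2CO3, MeOH–THF–H2O, rt; citric acid work-up
Reagents that add atoms: tert-butyldimethylsilyl chloride, CC(C)(C)[Si](C)(C)Cl
Why: Silylation of phenol and acid, then selective hydrolysis of the labile silyl ester under mild carbonate conditions, leaves the aryl silyl ether.

Step 13
Reactants: 19 diol; 22 protected vanillic acid
Product: 23 8,8-ethylenedioxy-4β-hydroxydaucan-6α-yl 4-(tert-butyldimethylsilyloxy)-3-methoxybenzoate
Conditions: DCC, DMAP (cat.), CH2Cl2, rt
Reagents that add atoms: none
Why: Steglich esterification; only the secondary C6 hydroxyl is acylated and the C6–O bond is not broken, so the configuration from step 11 is kept.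

Step 14
Reactants: 23 ester ketal
Product: 24 4β-hydroxy-8-oxodaucan-6α-yl 4-(tert-butyldimethylsilyloxy)-3-methoxybenzoate
Conditions: PPTS (cat.), acetone–H2O, 50 °C
Reagents that add atoms: water, O
Why: Mild acid-catalysed hydrolysis of the dioxolane; without base the β-acyloxy ketone does not eliminate, and the aryl silyl ether and tertiary alcohol survive.

Step 15
Reactants: 24 ketone
Product: 25 4β-hydroxydauc-8(14)-en-6α-yl 4-(tert-butyldimethylsilyloxy)-3-methoxybenzoate
Conditions: Zn, CH2Br2, TiCl4, THF–CH2Cl2, 0 °C to rt
Reagents that add atoms: dibromomethane, BrCBr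
Why: Takai–Lombardo methylenation: the non-basic zinc–titanium methylene reagent converts the ketone and not the ester, and avoids the enolisation that would expel the C6 acyloxy group.

Step 16
Reactants: 25 exocyclic alkene
Product: 26 4β,9α-dihydroxydauc-8(14)-en-6α-yl 4-(tert-butyldimethylsilyloxy)-3-methoxybenzoate
Conditions: SeO2 (cat.), t-BuOOH, CH2Cl2, rt
Reagents that add atoms: selenium dioxide, O=[Se]=O (catalytic oxygen carrier); tert-butyl hydroperoxide, CC(C)(C)OO (terminal oxygen source)
Why: SeO2 allylic oxidation (ene reaction, then [2,3]-sigmatropic shift) keeps the exocyclic alkene; C7–H is deactivated by the adjacent acyloxy group so C9 should react, and oxygen should arrive on the α face away from the C1 methyl, which sets C9.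

Step 17
Reactants: 26 silyl-protected target
Product: 27 4β,9α-dihydroxydauc-8(14)-en-6α-yl 4-hydroxy-3-methoxybenzoate (target)
Conditions: Bu4NF, AcOH, THF, 0 °C
Reagents that add atoms: none
Why: Fluoride cleaves the aryl silyl ether; buffering with acetic acid keeps the phenoxide from attacking the ester and leaves the alcohols and the alkene untouched.

## Compound list

1 | (S)-carvone | CC1=CC[C@@H](CC1=O)C(C)=C | starting material
2 | (2S,5S)-2-methyl-5-(propan-2-yl)cyclohexan-1-one (carvomenthone; trans epimer drawn, C2 epimer also present) | C[C@H]1CC[C@@H](CC1=O)C(C)C | intermediate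
3 | (S)-1-phenylethylamine | C[C@H](N)c1ccccc1 | starting material
4 | methyl vinyl ketone | CC(=O)C=C | starting material
5 | N-[(1S)-1-phenylethyl] imine of 2 (C2 and C=N geometry not fixed) | CC1CC[C@@H](CC1=N[C@@H](C)c1ccccc1)C(C)C | intermediate
6 | N-[(1S)-1-phenylethyl] imine of 7 (Michael adduct imine) | C[C@]1(CCC(C)=O)CC[C@@H](CC1=N[C@@H](C)c1ccccc1)C(C)C | intermediate
7 | (2R,5S)-2-methyl-2-(3-oxobutyl)-5-(propan-2-yl)cyclohexan-1-one | C[C@]1(CCC(C)=O)CC[C@@H](CC1=O)C(C)C | intermediate
8 | (4aR,7S)-4a-methyl-7-(propan-2-yl)-4,4a,5,6,7,8-hexahydronaphthalen-2(3H)-one | O=C1C=C2C[C@H](CC[C@]2(C)CC1)C(C)C | intermediate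
9 | 8,8-ethylenedioxy-4β-isopropyl-1β-methyldecal-5-ene | O1CCOC12CC3=C[C@@H](C(C)C)CC[C@]3(C)CC2 | intermediate
10 | 6α-bromo-8,8-ethylenedioxy-4β-isopropyl-1β-methyldecalin-5β-ol | O1CCOC12C[C@@]3(Br)[C@@H](O)[C@@H](C(C)C)CC[C@]3(C)CC2 | intermediate
11 | 5β,6β-epoxy-8,8-ethylenedioxy-4β-isopropyl-1β-methyldecalin | O1CCOC12C[C@@]34O[C@H]4[C@@H](C(C)C)CC[C@]3(C)CC2 | intermediate
12 | 8,8-ethylenedioxy-4β-isopropyl-1β-methyl-5α-(phenylselanyl)decalin-6β-ol (cis-fused) | O1CCOC12C[C@]3(O)[C@H]([Se]c4ccccc4)[C@@H](C(C)C)CC[C@]3(C)CC2 | intermediate
13 | selenoxide of 12 (configuration at selenium not fixed) | O1CCOC12C[C@]3(O)[C@H]([Se](=O)c4ccccc4)[C@@H](C(C)C)CC[C@]3(C)CC2 | intermediate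
14 | 8,8-ethylenedioxy-4-isopropyl-1β-methyldecal-4-en-6β-ol (cis-fused) | O1CCOC12C[C@]3(O)C=C(C(C)C)CC[C@]3(C)CC2 | intermediate
15 | cyclic 4β,5β-osmate ester of 16, TMEDA complex | O1CCOC12C[C@]3(O)[C@H]4O[Os](=O)(=O)O[C@@]4(C(C)C)CC[C@]3(C)CC2.CN(C)CCN(C)C | intermediate
16 | 8,8-ethylenedioxy-4α-isopropyl-1β-methyldecalin-4β,5β,6β-triol (cis-fused) | O1CCOC12C[C@]3(O)[C@@H](O)[C@](O)(C(C)C)CC[C@]3(C)CC2 | intermediate
17 | 8,8-ethylenedioxy-4β,6β-dihydroxy-4α-isopropyl-1β-methyldecalin-5β-yl methanesulfonate (rearrangement precursor) | O1CCOC12C[C@]3(O)[C@@H](OS(C)(=O)=O)[C@](O)(C(C)C)CC[C@]3(C)CC2 | intermediate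
18 | 8,8-ethylenedioxy-4β-hydroxydaucan-6-one (1β-methyl; 5α-H) | O1CCOC12CC(=O)[C@@H]3[C@](C)(CC[C@@]3(O)C(C)C)CC2 | intermediate
19 | 8,8-ethylenedioxydaucane-4β,6α-diol | O1CCOC12C[C@H](O)[C@@H]3[C@](C)(CC[C@@]3(O)C(C)C)CC2 | intermediate
20 | vanillic acid | COc1cc(ccc1O)C(=O)O | starting material
21 | tert-butyldimethylsilyl 4-(tert-butyldimethylsilyloxy)-3-methoxybenzoate | COc1cc(ccc1O[Si](C)(C)C(C)(C)C)C(=O)O[Si](C)(C)C(C)(C)C | intermediate
22 | 4-(tert-butyldimethylsilyloxy)-3-methoxybenzoic acid | COc1cc(ccc1O[Si](C)(C)C(C)(C)C)C(=O)O | intermediate
23 | 8,8-ethylenedioxy-4β-hydroxydaucan-6α-yl 4-(tert-butyldimethylsilyloxy)-3-methoxybenzoate | O1CCOC12C[C@H](OC(=O)c3ccc(O[Si](C)(C)C(C)(C)C)c(OC)c3)[C@@H]4[C@](C)(CC[C@@]4(O)C(C)C)CC2 | intermediate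
24 | 4β-hydroxy-8-oxodaucan-6α-yl 4-(tert-butyldimethylsilyloxy)-3-methoxybenzoate | O=C1C[C@H](OC(=O)c2ccc(O[Si](C)(C)C(C)(C)C)c(OC)c2)[C@@H]3[C@](C)(CC[C@@]3(O)C(C)C)CC1 | intermediate
25 | 4β-hydroxydauc-8(14)-en-6α-yl 4-(tert-butyldimethylsilyloxy)-3-methoxybenzoate | C=C1C[C@H](OC(=O)c2ccc(O[Si](C)(C)C(C)(C)C)c(OC)c2)[C@@H]3[C@](C)(CC[C@@]3(O)C(C)C)CC1 | intermediate
26 | 4β,9α-dihydroxydauc-8(14)-en-6α-yl 4-(tert-butyldimethylsilyloxy)-3-methoxybenzoate | C=C1C[C@H](OC(=O)c2ccc(O[Si](C)(C)C(C)(C)C)c(OC)c2)[C@@H]3[C@](C)(CC[C@@]3(O)C(C)C)C[C@@H]1O | intermediate
27 | (1R,4R,5S,6S,9S)-4,9-dihydroxydauc-8(14)-en-6-yl 4-hydroxy-3-methoxybenzoate (daucane numbering; CNP0330487.1) | C=C1C[C@H](OC(=O)c2ccc(O)c(OC)c2)[C@@H]2[C@](C)(CC[C@@]2(O)C(C)C)C[C@@H]1O | target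

## Step count and least certain steps

Total: 17 steps. Longest linear sequence: 16 steps (1 to 27 through steps 1–11 and 13–17); step 12 is a one-step side branch.

Step 10 (key step). The likely failure is loss of migration selectivity. The C3–C4 bond is also anti-periplanar to the sulfonate, and the alkoxide on C4 can push it onto C5, contracting ring A to an acylcyclopentane in competition with the wanted C1 shift. The fallback removes the second donor by changing the substrate. Setting out from 17, the less hindered tertiary hydroxyl on C4 is silylated (TESOTf, 2,6-lutidine, CH2Cl2, −78 °C) to give the 4-O-triethylsilyl ether of 17 F1. Only O6 can then form the aluminium alkoxide, and treatment with Et3Al gives the 4-O-triethylsilyl ether of 18 F2. HF·pyridine in THF then gives 18, where the route is rejoined.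

Step 8. The likely failure is poor facial selectivity of osmylation. If the hindered tertiary hydroxyl hydrogen-bonds weakly, the reagent may add anti to it on the α face, or the trisubstituted alkene may react sluggishly. The fallback replaces the dihydroxylation by an epoxide–carbonate sequence with overall retention. Setting out from 14, hydroxyl-directed epoxidation (VO(acac)2, t-BuOOH, CH2Cl2) gives the cis-fused 4β,5β-epoxy-6β-ol F3. Carbon dioxide insertion (CO2, Bu4NBr, 100 °C) opens C5 with bromide and recloses with the carbonate oxygen on C4. This double inversion gives the cyclic 4β,5β-carbonate F4, which NaOH in aqueous MeOH hydrolyses to 16.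

Step 11. The likely failure is slow ligand exchange at the crowded tertiary hydroxyl, so that intramolecular hydride delivery does not take place and the reduction stalls or loses its facial preference. The fallback accepts the opposite epimer and inverts it during esterification. Setting out from 18, NaBH4 in MeOH attacks the open α face and gives the 6β-alcohol F5. Mitsunobu esterification of F5 with 22 (PPh3, DIAD, THF) then inverts C6 and returns to the route at 23, so step 13 is not needed.

Step 16. The likely failures are poor facial selectivity in the oxygen transfer to C9, over-oxidation to the enone, and some attack at C7. The fallback sets C9 by hydride in place of oxygen delivery. Setting out from 25, material that carries oxygen at C9 on the wrong face, the 9β-alcohol F6, is oxidised together with any over-oxidised product by Dess–Martin periodinane to the 9-oxo enone F7. Luche reduction (NaBH4, CeCl3·7H2O, MeOH, −78 °C) then puts hydride on the face that oxygen had taken and gives 26. This fallback corrects the epimer only if the β face proved the less hindered one.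

## Further compounds

F1 | step 10 | 8,8-ethylenedioxy-6β-hydroxy-4α-isopropyl-1β-methyl-4β-(triethylsilyloxy)decalin-5β-yl methanesulfonate | O1CCOC12C[C@]3(O)[C@@H](OS(C)(=O)=O)[C@](O[Si](CC)(CC)CC)(C(C)C)CC[C@]3(C)CC2
F2 | step 10 | 8,8-ethylenedioxy-4β-(triethylsilyloxy)daucan-6-one | O1CCOC12CC(=O)[C@@H]3[C@](C)(CC[C@@]3(O[Si](CC)(CC)CC)C(C)C)CC2
F3 | step 8 | 4β,5β-epoxy-8,8-ethylenedioxy-4α-isopropyl-1β-methyldecalin-6β-ol (cis-fused) | O1CCOC12C[C@]3(O)[C@H]4O[C@@]4(C(C)C)CC[C@]3(C)CC2
F4 | step 8 | cyclic 4β,5β-carbonate of 16 | O1CCOC12C[C@]3(O)[C@H]4OC(=O)O[C@@]4(C(C)C)CC[C@]3(C)CC2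
F5 | step 11 | 8,8-ethylenedioxydaucane-4β,6β-diol | O1CCOC12C[C@@H](O)[C@@H]3[C@](C)(CC[C@@]3(O)C(C)C)CC2
F6 | step 16 | 4β,9β-dihydroxydauc-8(14)-en-6α-yl 4-(tert-butyldimethylsilyloxy)-3-methoxybenzoate | C=C1C[C@H](OC(=O)c2ccc(O[Si](C)(C)C(C)(C)C)c(OC)c2)[C@@H]3[C@](C)(CC[C@@]3(O)C(C)C)C[C@H]1O
F7 | step 16 | 4β-hydroxy-9-oxodauc-8(14)-en-6α-yl 4-(tert-butyldimethylsilyloxy)-3-methoxybenzoate | C=C1C[C@H](OC(=O)c2ccc(O[Si](C)(C)C(C)(C)C)c(OC)c2)[C@@H]3[C@](C)(CC[C@@]3(O)C(C)C)CC1=O
A1 | alternative 1 | 6α,9α-epidioxy-4β-(triethylsilyloxy)-14-(trimethylsilyl)dauc-7-ene | C[Si](C)(C)CC1=C[C@@H]2OO[C@H]1C[C@@]3(C)CC[C@@](O[Si](CC)(CC)CC)(C(C)C)[C@H]23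
A2 | alternative 1 | 4β-(triethylsilyloxy)-14-(trimethylsilyl)dauca-6,8-diene | C[Si](C)(C)CC1=CC[C@@]2(C)CC[C@@](O[Si](CC)(CC)CC)(C(C)C)[C@@H]2C=C1
A3 | alternative 2 | methyl 4,4-ethylenedioxy-1β-methylbicyclo[5.3.0]deca-5,8-diene-8-carboxylate (daucane numbering) | COC(=O)C1=CC[C@@]2(C)CCC3(OCCO3)C2=CC1
A4 | alternative 2 | 6-ethenyl-7-methyl-1,4-dioxaspiro[4.4]non-6-ene | C=CC1=C(C)CCC12OCCO2
A5 | alternative 2 | methyl 2-diazobut-3-enoate | COC(=O)C(=[N+]=[N-])C=C
A6 | alternative 3 | 4β-(tert-butyldimethylsilyloxy)-8,8-ethylenedioxy-2-oxodaucan-6α-yl 4-(tert-butyldimethylsilyloxy)-3-methoxybenzoate | O1CCOC12C[C@H](OC(=O)c3ccc(O[Si](C)(C)C(C)(C)C)c(OC)c3)[C@@H]5[C@](C)(C(=O)C[C@@]5(O[Si](C)(C)C(C)(C)C)C(C)C)CC2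
A7 | alternative 3 | diazomethyl ketone precursor of A6 (cycloheptane with C1 methyl and diazoacetyl, C5 silyloxy-isobutyl side chain, C6 ester, C8 dioxolane) | O1CCOC12C[C@H](OC(=O)c3ccc(O[Si](C)(C)C(C)(C)C)c(OC)c3)[C@@H]([C@H](O[Si](C)(C)C(C)(C)C)C(C)C)[C@](C)(C(=O)C=[N+]=[N-])CC2
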